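**Plan**
- Retrosynthesis: the C5 and C5' phenols are masked as methyl and benzyl ethers. Ring C is opened at O1–C2 to a 1,3-diketone, and the diketone is cut at C2–C3, which puts the ring B aroyl group back on O1 as an aryl ester.
- The ester is cut at O1–C(=O) into the ring A hydroxyacetophenone and the ring B acid. The acid is cut at its aryl–CO2H bond and at C5'–O, leading back to 3-bromo-4,5-dimethoxybenzaldehyde.
- Forward: the ring B acid is made in three steps and esterified onto O1. The aroyl group then migrates from O1 to C3 (C2–C3 formed, no ring closed), acid closes ring C through O1–C2, and BCl3 frees both phenols in one operation.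
- Enabling feature: C4–C3–C2 is a 1,3-dioxygenated three-carbon bridge between ring A and ring B, and O1 sits ortho to the C4 acyl group. An aroyl group placed on O1 is therefore within six-membered reach of the C3 enolate carbon.
- Rings A and B are bought as benzene rings; only ring C is built. The target has no stereocentre and no stereogenic double bond, so there is no stereochemistry to control.

Key step: step 5

Remark: compounds 1 and 7 are assumed to be purchasable. Diketone 10 is drawn as the diketo tautomer, although it should exist mainly as the chelated enol.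

**Route**

Step 1
Reactants: 1 3-bromo-4,5-dimethoxybenzaldehyde
Product: 3 3-bromo-4,5-dimethoxyphenol, via aryl formate 2 (not isolated)
Conditions: mCPBA, CH2Cl2, 0 °C to rt; aq NaHCO3 wash; then NaOH, MeOH/H2O, rt; HCl
Reagents that add atoms: mCPBA (3-chloroperoxybenzoic acid), O=C(OO)c1cccc(Cl)c1
Why: Baeyer–Villiger (Dakin-type) oxidation, in which the aryl group activated by its para methoxy group migrates in preference to hydrogen in the Criegee adduct to give the aryl formate, which base then hydrolyses to the phenol while the aryl bromide and methyl ethers stay untouched.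

Step 2
Reactants: 3 3-bromo-4,5-dimethoxyphenol
Product: 4 1-(benzyloxy)-3-bromo-4,5-dimethoxybenzene
Conditions: BnBr, K2CO3, DMF, rt
Reagents that add atoms: benzyl bromide, BrCc1ccccc1
Why: Williamson ether synthesis by SN2 attack of the phenoxide on benzyl bromide, giving a benzyl ether that should tolerate the later organolithium, acylation, base and brief acid conditions.

Step 3
Reactants: 4 1-(benzyloxy)-3-bromo-4,5-dimethoxybenzene
Product: 6 5-(benzyloxy)-2,3-dimethoxybenzoic acid, via aryllithium 5 (not isolated)
Conditions: n-BuLi, THF, −78 °C; CO2 (g), −78 °C to rt; aq HCl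
Reagents that add atoms: carbon dioxide, O=C=O
Why: Bromine–lithium exchange followed by carboxylation, the exchange at −78 °C being much faster than benzylic or ortho deprotonation, so the aryllithium (stabilised by its ortho methoxy group) is trapped by CO2 at the former C–Br carbon.

Step 4
Reactants: 6 5-(benzyloxy)-2,3-dimethoxybenzoic acid; 7 1-(6-hydroxy-2,3,4-trimethoxyphenyl)ethanone
Product: 9 2-acetyl-3,4,5-trimethoxyphenyl 5-(benzyloxy)-2,3-dimethoxybenzoate, via acid chloride 8 (not isolated)
Conditions: (COCl)2, DMF (cat.), CH2Cl2, 0 °C to rt, evaporate; then 7, pyridine, DMAP (cat.), 0 °C to rt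
Reagents that add atoms: none
Why: Acid chloride formation under Vilsmeier-type activation followed by DMAP-catalysed O-acylation of the phenol, which is the only nucleophilic site of 7 and is acylated in pyridine in the standard way for 2-hydroxyacetophenones.

Step 5
Reactants: 9 2-acetyl-3,4,5-trimethoxyphenyl 5-(benzyloxy)-2,3-dimethoxybenzoate
Product: 10 1-[5-(benzyloxy)-2,3-dimethoxyphenyl]-3-(6-hydroxy-2,3,4-trimethoxyphenyl)propane-1,3-dione
Conditions: KOH (powdered, 3 equiv), dry pyridine, 50 °C; cold aq HCl
Reagents that add atoms: none
Why: KOH removes a proton from the acetyl methyl group of 9, the only enolisable C–H in the molecule, and the enolate carbon (C3) adds to the neighbouring ester carbonyl (the future C2) through a six-membered cyclic tetrahedral intermediate that collapses by expelling the ring A phenoxide, so the aroyl group moves from O1 to C3 and the C2–C3 bond is formed. This is the Baker–Venkataraman rearrangement, an intramolecular Claisen-type O-to-C acyl transfer of 2-aroyloxyacetophenones. No ring is closed, because the cyclic intermediate reopens, and no stereocentre is created. The selectivity required is C-acylation over hydroxide cleavage of the aryl ester: powdered KOH in dry pyridine keeps free water low, the intramolecular six-membered delivery should outpace bimolecular attack on an ester carbonyl shielded by the ortho methoxy group, and the doubly deprotonated product (phenoxide plus chelated diketone enolate) is a thermodynamic sink. The ester tether also decides which ring becomes A and which B, and avoids an intermolecular Claisen condensation on the hindered 2-methoxyaroyl group.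

Step 6
Reactants: 10 1-[5-(benzyloxy)-2,3-dimethoxyphenyl]-3-(6-hydroxy-2,3,4-trimethoxyphenyl)propane-1,3-dione
Product: 11 2-[5-(benzyloxy)-2,3-dimethoxyphenyl]-5,6,7-trimethoxy-4H-chromen-4-one
Conditions: H2SO4 (cat.), AcOH, 90 °C
Reagents that add atoms: none
Why: Acid-catalysed cyclodehydration, in which the ring A phenol adds to the protonated aroyl carbonyl in a 6-exo-trig closure to form O1–C2 and the resulting hemiketal loses water to the aromatic pyranone (ring C), brief heating with catalytic acid being tolerated by an aryl benzyl ether.

Step 7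
Reactants: 11 2-[5-(benzyloxy)-2,3-dimethoxyphenyl]-5,6,7-trimethoxy-4H-chromen-4-one
Product: 12 5-hydroxy-2-(5-hydroxy-2,3-dimethoxyphenyl)-6,7-dimethoxy-4H-chromen-4-one
Conditions: BCl3 (5 equiv), pentamethylbenzene (3 equiv), CH2Cl2, −78 °C, then 0 °C; aq HCl
Reagents that add atoms: none
Why: Lewis acid ether cleavage, in which BCl3 removes the aryl benzyl group at −78 °C with pentamethylbenzene trapping the benzyl cation, and on warming the BCl3 bound to the C4 carbonyl chelates the peri C5 oxygen so that chloride removes only that methyl group and the unchelated methoxy groups at C6, C7, C2' and C3' remain.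

**Compound list**

1 | 3-bromo-4,5-dimethoxybenzaldehyde | COc1cc(C=O)cc(Br)c1OC | starting material
2 | 3-bromo-4,5-dimethoxyphenyl formate | COc1cc(OC=O)cc(Br)c1OC | intermediate
3 | 3-bromo-4,5-dimethoxyphenol | COc1cc(O)cc(Br)c1OC | intermediate
4 | 1-(benzyloxy)-3-bromo-4,5-dimethoxybenzene | COc1cc(OCc2ccccc2)cc(Br)c1OC | intermediate
5 | [5-(benzyloxy)-2,3-dimethoxyphenyl]lithium | [Li]c1cc(OCc2ccccc2)cc(OC)c1OC | intermediate
6 | 5-(benzyloxy)-2,3-dimethoxybenzoic acid | COc1cc(OCc2ccccc2)cc(C(=O)O)c1OC | intermediate
7 | 1-(6-hydroxy-2,3,4-trimethoxyphenyl)ethanone | CC(=O)c1c(O)cc(OC)c(OC)c1OC | starting material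
8 | 5-(benzyloxy)-2,3-dimethoxybenzoyl chloride | COc1cc(OCc2ccccc2)cc(C(=O)Cl)c1OC | intermediate
9 | 2-acetyl-3,4,5-trimethoxyphenyl 5-(benzyloxy)-2,3-dimethoxybenzoate | CC(=O)c1c(OC(=O)c2cc(OCc3ccccc3)cc(OC)c2OC)cc(OC)c(OC)c1OC | intermediate
10 | 1-[5-(benzyloxy)-2,3-dimethoxyphenyl]-3-(6-hydroxy-2,3,4-trimethoxyphenyl)propane-1,3-dione | COc1cc(OCc2ccccc2)cc(C(=O)CC(=O)c2c(O)cc(OC)c(OC)c2OC)c1OC | intermediate
11 | 2-[5-(benzyloxy)-2,3-dimethoxyphenyl]-5,6,7-trimethoxy-4H-chromen-4-one | COc1cc(OCc2ccccc2)cc(-c2cc(=O)c3c(OC)c(OC)c(OC)cc3o2)c1OC | intermediate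
12 | 5-hydroxy-2-(5-hydroxy-2,3-dimethoxyphenyl)-6,7-dimethoxy-4H-chromen-4-one | COc1cc(O)cc(-c2cc(=O)c3c(O)c(OC)c(OC)cc3o2)c1OC | target

**Step count and risks**

Total step count: 7. Longest linear sequence: 7 steps (1 to 12); acetophenone 7 enters at step 4.

Steps most likely to fail:

1. Step 5. Hydroxide cleavage of the hindered aryl ester, or retro-Claisen fragmentation of the diketone, may compete with the acyl migration. The fallback gives up the ester tether and forms the same C2–C3 bond at the chalcone oxidation level. It sets out from bromide 4 and rejoins the route at flavone 11. The aryllithium 5, generated from 4 as in step 3, is quenched with DMF to give 5-(benzyloxy)-2,3-dimethoxybenzaldehyde F1. Claisen–Schmidt condensation of this aldehyde with acetophenone 7 (KOH, EtOH, rt; aq HCl) should give (E)-3-[5-(benzyloxy)-2,3-dimethoxyphenyl]-1-(6-hydroxy-2,3,4-trimethoxyphenyl)prop-2-en-1-one F2. Oxidative cyclisation of the 2'-hydroxychalcone with I2 (cat.) in DMSO at 120 °C should then deliver 11.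

2. Step 7. Dealkylation may run on to the C6 methoxy group next to the boron chelate or to a ring B methoxy group, or the benzyl cation may re-attack the electron-rich C8 position if scavenging is incomplete. The fallback separates the two deprotections. It sets out from 11 and rejoins at 12. Hydrogenolysis (H2, 1 atm, Pd/C (palladium metal on carbon), EtOAc/MeOH, rt) should give 2-(5-hydroxy-2,3-dimethoxyphenyl)-5,6,7-trimethoxy-4H-chromen-4-one F3. A milder chelation-controlled demethylation with AlCl3 in MeCN (rt to 50 °C; aq HCl) should then remove only the C5 methyl group to give 12, with no benzyl cation present.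

3. Step 3. Benzylic deprotonation followed by Wittig rearrangement, or protonation or butylation of the aryllithium before CO2 trapping, may erode the carboxylation. The fallback replaces organolithium chemistry by palladium-catalysed carbonylation. It sets out from 4 and rejoins at 6. Methoxycarbonylation of 4 (Pd(OAc)2, dppf, CO, Et3N, MeOH/DMF, 80 °C) should give methyl 5-(benzyloxy)-2,3-dimethoxybenzoate F4, and saponification (LiOH, THF/H2O; HCl) should give acid 6.

**Further compounds**

F1 | step 5 | 5-(benzyloxy)-2,3-dimethoxybenzaldehyde | COc1cc(OCc2ccccc2)cc(C=O)c1OC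
F2 | step 5 | (E)-3-[5-(benzyloxy)-2,3-dimethoxyphenyl]-1-(6-hydroxy-2,3,4-trimethoxyphenyl)prop-2-en-1-one | COc1cc(OCc2ccccc2)cc(/C=C/C(=O)c2c(O)cc(OC)c(OC)c2OC)c1OC
F3 | step 7 | 2-(5-hydroxy-2,3-dimethoxyphenyl)-5,6,7-trimethoxy-4H-chromen-4-one | COc1cc(O)cc(-c2cc(=O)c3c(OC)c(OC)c(OC)cc3o2)c1OC
F4 | step 3 | methyl 5-(benzyloxy)-2,3-dimethoxybenzoate | COC(=O)c1cc(OCc2ccccc2)cc(OC)c1OC
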